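**Retrosynthetic overview**

- The strategy rests on the quaternary C4, which carries methyl C18 and the oxygenated C19 (axial, cis to C20) and heads the C4–C5–C10–C9 spine of the trans-fused A/B decalin; this is the pattern a 2-methylacetoacetate radical leaves after cyclising along an (E,E)-polyene.
- Key disconnection: C4–C5 (ring A, closed first) and C9–C10 (ring B, closed second) by Mn(OAc)3/Cu(OAc)2 oxidative radical bicyclisation of a (−)-8-phenylmenthyl α-methyl β-keto ester, which also leaves the C8(17) olefin.
- The cyclisation precursor comes from γ-alkylation (C1–C2 bond) of the auxiliary 2-methylacetoacetate dianion with the E-allylic bromide made from ketalised geranylacetone by SeO2 oxidation of its terminal E-methyl group.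
- After the rings: ester to C19 carbinol, C3 deoxygenation, C8(17) to C7 olefin shift, C13 methyl ketone to alkyne to ynoate to (13Z)-enoate with Me2CuLi, angelate ester, release of the C15 acid.

Key step: step 6

Assumption: the (−)-8-phenylmenthyl ester is taken to expose the face of the C4 radical that leads to the 4α-methyl, 10β-methyl series drawn; if the sense is the opposite one, the enantiomeric auxiliary is used and nothing else changes. Labdane numbering is used for all bicyclic compounds.

**Route**

Step 1
Reactants: 1 geranylacetone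
Product: 2 2-[(3E)-4,8-dimethylnona-3,7-dien-1-yl]-2-methyl-1,3-dioxolane
Conditions: ethylene glycol, PPTS (cat.), benzene, reflux, Dean–Stark
Reagents that add atoms: ethylene glycol, OCCO
Why: Acid-catalysed ketalisation with azeotropic removal of water goes to completion, and the mild pyridinium acid should leave both trisubstituted olefins untouched.

Step 2
Reactants: 2 geranylacetone dioxolane
Product: 3 (2E,6E)-2,6-dimethyl-9-(2-methyl-1,3-dioxolan-2-yl)nona-2,6-dien-1-ol
Conditions: SeO2 (cat.), t-BuOOH, CH2Cl2, 0 °C to rt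
Reagents that add atoms: tert-butyl hydroperoxide, CC(C)(C)OO (the oxygen is relayed by catalytic SeO2, O=[Se]=O)
Why: Riley-type catalytic SeO2 allylic oxidation (ene reaction then [2,3]-sigmatropic shift) attacks the most electron-rich and least hindered terminal olefin and oxidises its E-methyl group, which fixes the 2E geometry of the allylic alcohol.

Step 3
Reactants: 3 E-allylic alcohol
Product: 4 2-[(3E,7E)-9-bromo-4,8-dimethylnona-3,7-dien-1-yl]-2-methyl-1,3-dioxolane
Conditions: CBr4, PPh3, CH2Cl2, 0 °C
Reagents that add atoms: carbon tetrabromide, BrC(Br)(Br)Br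
Why: Appel bromination goes through an alkoxyphosphonium ion under non-acidic conditions, so the primary allylic bromide should form without allylic transposition, loss of E geometry or loss of the dioxolane.

Step 4
Reactants: 5 ethyl 2-methylacetoacetate; 6 (−)-8-phenylmenthol
Product: 7 (−)-8-phenylmenthyl 2-methyl-3-oxobutanoate (C2 epimers)
Conditions: DMAP (cat.), toluene, reflux, EtOH distilled off
Reagents that add atoms: none
Why: DMAP-catalysed transesterification of an enolisable β-keto ester is driven by removal of ethanol and installs the auxiliary on the small fragment before the chain is attached.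

Step 5
Reactants: 7 (−)-8-phenylmenthyl 2-methyl-3-oxobutanoate; 4 allylic bromide
Product: 9 (−)-8-phenylmenthyl (6E,10E)-2,6,10-trimethyl-13-(2-methyl-1,3-dioxolan-2-yl)-3-oxotrideca-6,10-dienoate (cyclisation precursor; C2 epimers), via sodium lithium dianion 8 (not isolated)
Conditions: NaH, THF, 0 °C; n-BuLi, 0 °C; then 4, 0 °C to rt; H2O
Reagents that add atoms: none
Why: In this β-keto ester dianion γ-alkylation (Weiler alkylation) the terminal carbanion is the more reactive site and displaces the primary allylic bromide by SN2 with retention of the E geometry, while the epimeric α-carbon is irrelevant because it becomes a planar radical.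

Step 6
Reactants: 9 cyclisation precursor
Product: 10 (−)-8-phenylmenthyl 13,13-(ethylenedioxy)-3-oxo-14,15-dinorlabd-8(17)-en-19-oate (4α-methyl, 4β-ester, 5α-H, 9β side chain, 10β-methyl)
Conditions: Mn(OAc)3·2H2O (2.2 equiv), Cu(OAc)2·H2O (1 equiv), degassed EtOH, rt
Reagents that add atoms: none
Why: Mn(OAc)3 converts the β-keto ester into its manganese enolate and inner-sphere electron transfer (trivalent to divalent manganese) gives the electrophilic tertiary C4 radical; this adds 6-endo-trig to C5 (ring A), the resulting tertiary C10 radical adds 6-endo-trig to C9 (ring B), and Cu(OAc)2 captures the tertiary C8 radical and loses copper hydride toward the unhindered C17 methyl to give the exocyclic olefin. The closest known reaction type is the oxidative free-radical polyene cyclisation of α-alkyl β-keto esters with Mn(OAc)3 and Cu(OAc)2, including 8-phenylmenthyl esters. C5, C10 and C9 follow from the two E olefins reacting through a chair–chair transition state (5α-H and 10β-methyl trans, 9β side chain equatorial), and at C4 the ketone stays in the ring with the ester axial, cis to C20, and C18 equatorial. The absolute sense is set at C4 by the auxiliary, whose phenyl ring lies over one face of the planar radical so that C5 bonds to the open face. The step needs endo rather than 5-exo closure twice, secured by the trisubstituted olefins (attack at the CH terminus gives tertiary radicals), and it needs oxidation only after the second closure, secured because ring closure of the C10 radical outruns its capture by copper. Ethanol instead of acetic acid keeps the medium mild enough for the dioxolane.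

Step 7
Reactants: 10 bicyclic keto ester
Product: 11 13,13-(ethylenedioxy)-14,15-dinorlabd-8(17)-ene-3β,19-diol
Conditions: LiAlH4, THF, 0 °C to reflux; aqueous NaOH work-up; 6 recovered
Reagents that add atoms: none
Why: Hydride reduction with LiAlH4 reduces the C3 ketone and, at reflux, the hindered neopentyl ester to the C19 carbinol while releasing the auxiliary, and the C3 carbinol configuration (3β expected from axial hydride delivery on the α face) is of no consequence because C3 is deoxygenated later.

Step 8
Reactants: 11 3β,19-diol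
Product: 12 19-(tert-butyldiphenylsilyloxy)-13,13-(ethylenedioxy)-14,15-dinorlabd-8(17)-en-3β-ol
Conditions: TBDPSCl, imidazole, DMF, 0 °C to rt
Reagents that add atoms: tert-butyl(chloro)diphenylsilane, CC(C)(C)[Si](Cl)(c1ccccc1)c1ccccc1
Why: Silylation with the bulky chlorosilane should discriminate the primary C19 hydroxyl from the secondary neopentyl C3 hydroxyl, and the TBDPS ether is chosen because it survives the later acidic ketal hydrolysis.

Step 9
Reactants: 12 C19 silyl ether
Product: 13 O-[19-(tert-butyldiphenylsilyloxy)-13,13-(ethylenedioxy)-14,15-dinorlabd-8(17)-en-3β-yl] 1H-imidazole-1-carbothioate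
Conditions: 1,1'-thiocarbonyldiimidazole, DMAP (cat.), toluene, 90 °C
Reagents that add atoms: 1,1'-thiocarbonyldiimidazole, S=C(n1ccnc1)n1ccnc1
Why: Thioacylation of the remaining C3 alcohol under neutral conditions gives the substrate for radical deoxygenation without the alkoxide that could trigger silyl migration or retro-aldol-type side reactions.

Step 10
Reactants: 13 C3 imidazolyl thiocarbonate
Product: 14 19-(tert-butyldiphenylsilyloxy)-13,13-(ethylenedioxy)-14,15-dinorlabd-8(17)-ene
Conditions: Bu3SnH, AIBN (cat.), toluene, reflux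
Reagents that add atoms: none
Why: In the Barton–McCombie deoxygenation the stannyl radical adds to the thiocarbonyl sulfur, the secondary C3 radical is released and reduced by Bu3SnH, and the ketal, silyl ether and 1,1-disubstituted olefin are inert to the chain.

Step 11
Reactants: 14 C8(17) olefin
Product: 15 19-(tert-butyldiphenylsilyloxy)-13,13-(ethylenedioxy)-14,15-dinorlabd-7-ene
Conditions: Co(salen-tBu,tBu)Cl [chloro(N,N'-bis(3,5-di-tert-butylsalicylidene)-1,2-cyclohexanediaminato)cobalt, trivalent cobalt] (cat.), PhSiH3 (cat.), benzene, rt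
Reagents that add atoms: none
Why: In this cobalt-hydride hydrogen-atom-transfer olefin isomerisation, reversible H-atom delivery to C17 gives the tertiary C8 radical and the cobalt catalyst takes back the accessible C7 hydrogen in preference to the hindered tertiary C9–H, so the 1,1-disubstituted olefin moves by one position to the trisubstituted C7=C8 olefin under neutral conditions that spare the dioxolane and leave C9 configured.

Step 12
Reactants: 15 C7 olefin dioxolane
Product: 16 19-(tert-butyldiphenylsilyloxy)-14,15-dinorlabd-7-en-13-one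
Conditions: PPTS (cat.), acetone/H2O 9:1, 55 °C
Reagents that add atoms: water, O
Why: Mild acid-catalysed ketal hydrolysis frees the C13 methyl ketone, and the TBDPS ether and the trisubstituted olefin are stable to the pyridinium acid.

Step 13
Reactants: 16 methyl ketone
Product: 18 terminal alkyne 19-(tert-butyldiphenylsilyloxy)-15,16-dinorlabd-7-en-13-yne, via enol diethyl phosphate 17 (not isolated)
Conditions: LiN(iPr)2 (1.1 equiv), THF, −78 °C; ClP(O)(OEt)2, −78 °C to rt; LiN(iPr)2 (2.3 equiv), −78 °C to rt; H2O
Reagents that add atoms: none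
Why: In this methyl ketone to terminal alkyne conversion through the enol phosphate, kinetic deprotonation occurs at the methyl group, the enolate is O-phosphorylated, and base-induced elimination of phosphate followed by acetylide formation delivers C13≡C14 with the former methyl carbon as C14.

Step 14
Reactants: 18 terminal alkyne
Product: 20 tert-butyl 19-(tert-butyldiphenylsilyloxy)-16-norlabd-7-en-13-yn-15-oate, via lithium acetylide 19 (not isolated)
Conditions: n-BuLi, THF, −78 °C; Boc2O, −78 to 0 °C
Reagents that add atoms: di-tert-butyl dicarbonate, CC(C)(C)OC(=O)OC(=O)OC(C)(C)C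
Why: C-acylation of the lithium acetylide with the dicarbonate adds C15 as a tert-butyl ester, chosen because it can be removed at the end without touching the angelate.

Step 15
Reactants: 20 tert-butyl ynoate
Product: 21 tert-butyl (13Z)-19-(tert-butyldiphenylsilyloxy)labda-7,13-dien-15-oate
Conditions: Me2CuLi (from CuI and MeLi), THF, −78 °C; MeOH, −78 °C
Reagents that add atoms: lithium dimethylcuprate, [Li+].C[Cu-]C
Why: Conjugate addition of the Gilman cuprate to the ynoate is a syn carbocupration, and protonation of the vinylcopper at −78 °C with retention places the new C16 methyl cis to H14, that is C12 cis to the ester, which is the 13Z geometry of the target.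

Step 16
Reactants: 21 silyl ether Z-enoate
Product: 22 tert-butyl (13Z)-19-hydroxylabda-7,13-dien-15-oate
Conditions: TBAF, THF, rt to 40 °C
Reagents that add atoms: none
Why: Fluoride-mediated desilylation, driven by the strong Si–F bond, frees the C19 alcohol without affecting the tert-butyl enoate or either olefin.

Step 17
Reactants: 22 C19 alcohol; 23 angelic acid
Product: 24 tert-butyl (13Z)-19-angeloyloxylabda-7,13-dien-15-oate
Conditions: 23, 2,4,6-Cl3C6H2COCl, Et3N, toluene, rt; then 22, 80 °C
Reagents that add atoms: none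
Why: Yamaguchi-type esterification through the mixed 2,4,6-trichlorobenzoic anhydride, run without a nucleophilic amine catalyst, acylates the neopentyl alcohol at the less hindered angeloyl carbonyl and avoids the addition–elimination pathway that would isomerise angelate to tiglate.

Step 18
Reactants: 24 angelate tert-butyl ester
Product: 26 (13Z)-19-angeloyloxylabda-7,13-dien-15-oic acid (target CNP0249147.1), via trimethylsilyl ester 25 (not isolated)
Conditions: TMSOTf, 2,6-lutidine, CH2Cl2, 0 °C to rt; aqueous work-up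
Reagents that add atoms: none
Why: Silyl-triflate-mediated tert-butyl ester cleavage (carbonyl O-silylation, loss of the tert-butyl cation as isobutene, hydrolysis of the silyl ester on work-up) runs under buffered non-protic conditions that should spare the C7 olefin, the primary angelate and the 13Z geometry.

**Compound list**

1 | geranylacetone, (5E)-6,10-dimethylundeca-5,9-dien-2-one | CC(C)=CCC/C(C)=C/CCC(C)=O | starting material
2 | 2-[(3E)-4,8-dimethylnona-3,7-dien-1-yl]-2-methyl-1,3-dioxolane | CC(C)=CCC/C(C)=C/CCC1(C)OCCO1 | intermediate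
3 | (2E,6E)-2,6-dimethyl-9-(2-methyl-1,3-dioxolan-2-yl)nona-2,6-dien-1-ol | OC/C(C)=C/CC/C(C)=C/CCC1(C)OCCO1 | intermediate
4 | 2-[(3E,7E)-9-bromo-4,8-dimethylnona-3,7-dien-1-yl]-2-methyl-1,3-dioxolane | BrC/C(C)=C/CC/C(C)=C/CCC1(C)OCCO1 | intermediate
5 | ethyl 2-methylacetoacetate (ethyl 2-methyl-3-oxobutanoate) | CCOC(=O)C(C)C(C)=O | starting material
6 | (−)-8-phenylmenthol, (1R,2S,5R)-5-methyl-2-(2-phenylpropan-2-yl)cyclohexan-1-ol | CC(C)(c1ccccc1)[C@@H]1CC[C@@H](C)C[C@H]1O | starting material
7 | (−)-8-phenylmenthyl 2-methyl-3-oxobutanoate (C2 epimers) | CC(C)(c1ccccc1)[C@@H]1CC[C@@H](C)C[C@H]1OC(=O)C(C)C(C)=O | intermediate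
8 | sodium lithium dianion of 7 (not isolated) | CC(C)(c1ccccc1)[C@@H]1CC[C@@H](C)C[C@H]1OC(=O)[C-](C)C(=O)[CH2-].[Na+].[Li+] | intermediate
9 | (−)-8-phenylmenthyl (6E,10E)-2,6,10-trimethyl-13-(2-methyl-1,3-dioxolan-2-yl)-3-oxotrideca-6,10-dienoate (C2 epimers) | CC(C)(c1ccccc1)[C@@H]1CC[C@@H](C)C[C@H]1OC(=O)C(C)C(=O)CC/C(C)=C/CC/C(C)=C/CCC1(C)OCCO1 | intermediate
10 | (−)-8-phenylmenthyl 13,13-(ethylenedioxy)-3-oxo-14,15-dinorlabd-8(17)-en-19-oate (4α-methyl, 4β-ester, 5α-H, 9β side chain, 10β-methyl) | CC(C)(c1ccccc1)[C@@H]1CC[C@@H](C)C[C@H]1OC(=O)[C@@]1(C)C(=O)CC[C@]2(C)[C@@H](CCC3(C)OCCO3)C(=C)CC[C@@H]12 | intermediate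
11 | 13,13-(ethylenedioxy)-14,15-dinorlabd-8(17)-ene-3β,19-diol (3β drawn as the expected epimer; either epimer serves) | OC[C@@]1(C)[C@@H](O)CC[C@]2(C)[C@@H](CCC3(C)OCCO3)C(=C)CC[C@@H]12 | intermediate
12 | 19-(tert-butyldiphenylsilyloxy)-13,13-(ethylenedioxy)-14,15-dinorlabd-8(17)-en-3β-ol | CC(C)(C)[Si](c1ccccc1)(c1ccccc1)OC[C@@]1(C)[C@@H](O)CC[C@]2(C)[C@@H](CCC3(C)OCCO3)C(=C)CC[C@@H]12 | intermediate
13 | O-[19-(tert-butyldiphenylsilyloxy)-13,13-(ethylenedioxy)-14,15-dinorlabd-8(17)-en-3β-yl] 1H-imidazole-1-carbothioate | CC(C)(C)[Si](c1ccccc1)(c1ccccc1)OC[C@@]1(C)[C@@H](OC(=S)n4ccnc4)CC[C@]2(C)[C@@H](CCC3(C)OCCO3)C(=C)CC[C@@H]12 | intermediate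
14 | 19-(tert-butyldiphenylsilyloxy)-13,13-(ethylenedioxy)-14,15-dinorlabd-8(17)-ene | CC(C)(C)[Si](c1ccccc1)(c1ccccc1)OC[C@@]1(C)CCC[C@]2(C)[C@@H](CCC3(C)OCCO3)C(=C)CC[C@@H]12 | intermediate
15 | 19-(tert-butyldiphenylsilyloxy)-13,13-(ethylenedioxy)-14,15-dinorlabd-7-ene | CC(C)(C)[Si](c1ccccc1)(c1ccccc1)OC[C@@]1(C)CCC[C@]2(C)[C@@H](CCC3(C)OCCO3)C(C)=CC[C@@H]12 | intermediate
16 | 19-(tert-butyldiphenylsilyloxy)-14,15-dinorlabd-7-en-13-one | CC(C)(C)[Si](c1ccccc1)(c1ccccc1)OC[C@@]1(C)CCC[C@]2(C)[C@@H](CCC(C)=O)C(C)=CC[C@@H]12 | intermediate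
17 | diethyl 19-(tert-butyldiphenylsilyloxy)-14,15-dinorlabda-7,13(16)-dien-13-yl phosphate (not isolated) | CC(C)(C)[Si](c1ccccc1)(c1ccccc1)OC[C@@]1(C)CCC[C@]2(C)[C@@H](CCC(=C)OP(=O)(OCC)OCC)C(C)=CC[C@@H]12 | intermediate
18 | 19-(tert-butyldiphenylsilyloxy)-15,16-dinorlabd-7-en-13-yne | CC(C)(C)[Si](c1ccccc1)(c1ccccc1)OC[C@@]1(C)CCC[C@]2(C)[C@@H](CCC#C)C(C)=CC[C@@H]12 | intermediate
19 | lithium acetylide of 18 (not isolated) | CC(C)(C)[Si](c1ccccc1)(c1ccccc1)OC[C@@]1(C)CCC[C@]2(C)[C@@H](CCC#[C-])C(C)=CC[C@@H]12.[Li+] | intermediate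
20 | tert-butyl 19-(tert-butyldiphenylsilyloxy)-16-norlabd-7-en-13-yn-15-oate | CC(C)(C)[Si](c1ccccc1)(c1ccccc1)OC[C@@]1(C)CCC[C@]2(C)[C@@H](CCC#CC(=O)OC(C)(C)C)C(C)=CC[C@@H]12 | intermediate
21 | tert-butyl (13Z)-19-(tert-butyldiphenylsilyloxy)labda-7,13-dien-15-oate | CC(C)(C)[Si](c1ccccc1)(c1ccccc1)OC[C@@]1(C)CCC[C@]2(C)[C@@H](CC/C(C)=C\C(=O)OC(C)(C)C)C(C)=CC[C@@H]12 | intermediate
22 | tert-butyl (13Z)-19-hydroxylabda-7,13-dien-15-oate | OC[C@@]1(C)CCC[C@]2(C)[C@@H](CC/C(C)=C\C(=O)OC(C)(C)C)C(C)=CC[C@@H]12 | intermediate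
23 | angelic acid, (2Z)-2-methylbut-2-enoic acid | C/C=C(/C)C(=O)O | starting material
24 | tert-butyl (13Z)-19-angeloyloxylabda-7,13-dien-15-oate | C/C=C(/C)C(=O)OC[C@@]1(C)CCC[C@]2(C)[C@@H](CC/C(C)=C\C(=O)OC(C)(C)C)C(C)=CC[C@@H]12 | intermediate
25 | trimethylsilyl (13Z)-19-angeloyloxylabda-7,13-dien-15-oate (not isolated) | C/C=C(/C)C(=O)OC[C@@]1(C)CCC[C@]2(C)[C@@H](CC/C(C)=C\C(=O)O[Si](C)(C)C)C(C)=CC[C@@H]12 | intermediate
26 | (13Z)-19-angeloyloxylabda-7,13-dien-15-oic acid, CNP0249147.1 | C/C=C(/C)C(=O)OC[C@@]1(C)CCC[C@]2(C)[C@@H](CC/C(C)=C\C(=O)O)C(C)=CC[C@@H]12 | target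

**Step count**

Total step count: 18.
Longest linear sequence: 17 steps (steps 1–3 and 5–18, from geranylacetone 1 to target 26); step 4 is the one-step side branch.

**Steps most likely to fail**

Step 6. The auxiliary may discriminate the two faces of the C4 radical poorly, so that the two diastereomeric trans-decalins form without useful bias. The fallback replaces auxiliary control by a covalent resolution and sets out from bromide 4 and ethyl ester 5. The dianion of 5 (NaH, then n-BuLi, THF) is alkylated with 4 to give ethyl (6E,10E)-2,6,10-trimethyl-13-(2-methyl-1,3-dioxolan-2-yl)-3-oxotrideca-6,10-dienoate F1. Cyclisation with Mn(OAc)3 and Cu(OAc)2 in ethanol gives the racemic ethyl 13,13-(ethylenedioxy)-3-oxo-14,15-dinorlabd-8(17)-en-19-oate F2. NaBH4 in methanol reduces the ketone to the racemic ethyl 3β-hydroxy ester F3. Esterification with (S)-O-methylmandelic acid (DCC, catalytic DMAP) and chromatographic separation of the two diastereomers gives the (2S)-2-methoxy-2-phenylacetate of the required series F4. LiAlH4 in refluxing THF then cleaves the mandelate and reduces the ethyl ester, and the sequence comes back to the route at diol 11.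

Step 11. The hydrogen back-transfer may lose regiocontrol (C9–H instead of C7–H, giving the tetrasubstituted C8=C9 olefin), or the isomerisation may stall. The fallback builds the C7 olefin regiospecifically and sets out from 14, the only stage with no other olefin. Ozonolysis (O3, CH2Cl2/MeOH, −78 °C, then Me2S) gives 19-(tert-butyldiphenylsilyloxy)-13,13-(ethylenedioxy)-14,15,17-trinorlabdan-8-one F5. Kinetic deprotonation at the C7 methylene with KN(SiMe3)2 at −78 °C and trapping with PhNTf2 gives the C7 enol triflate 19-(tert-butyldiphenylsilyloxy)-13,13-(ethylenedioxy)-14,15,17-trinorlabd-7-en-8-yl trifluoromethanesulfonate F6. Coupling with Me2CuLi in THF installs the C17 methyl, and the sequence comes back to the route at 15.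

Step 17. The slow acylation of the hindered axial neopentyl alcohol may let the angeloyl group isomerise to tigloyl, or may not go to completion. The fallback builds the Z olefin on the ester after acylation and sets out from 22. Esterification with 2-[bis(2,2,2-trifluoroethoxy)phosphoryl]propanoic acid (DCC, DMAP, CH2Cl2; the acid is obtained by saponifying its commercial ester) gives tert-butyl (13Z)-19-{2-[bis(2,2,2-trifluoroethoxy)phosphoryl]propanoyloxy}labda-7,13-dien-15-oate F7. Still–Gennari olefination (KN(SiMe3)2, 18-crown-6, THF, −78 °C, then acetaldehyde) should form the (Z)-2-methylbut-2-enoate, and the sequence comes back to the route at 24.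

Further compounds
F1 | step 6 | ethyl (6E,10E)-2,6,10-trimethyl-13-(2-methyl-1,3-dioxolan-2-yl)-3-oxotrideca-6,10-dienoate (C2 epimers) | CCOC(=O)C(C)C(=O)CC/C(C)=C/CC/C(C)=C/CCC1(C)OCCO1
F2 | step 6 | racemic ethyl 13,13-(ethylenedioxy)-3-oxo-14,15-dinorlabd-8(17)-en-19-oate (relative configuration; the needed enantiomer is drawn) | CCOC(=O)[C@@]1(C)C(=O)CC[C@]2(C)[C@@H](CCC3(C)OCCO3)C(=C)CC[C@@H]12
F3 | step 6 | racemic ethyl 13,13-(ethylenedioxy)-3β-hydroxy-14,15-dinorlabd-8(17)-en-19-oate (relative configuration; the needed enantiomer is drawn) | CCOC(=O)[C@@]1(C)[C@@H](O)CC[C@]2(C)[C@@H](CCC3(C)OCCO3)C(=C)CC[C@@H]12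
F4 | step 6 | ethyl 13,13-(ethylenedioxy)-3β-[(2S)-2-methoxy-2-phenylacetoxy]-14,15-dinorlabd-8(17)-en-19-oate (separated diastereomer of the needed series) | CCOC(=O)[C@@]1(C)[C@@H](OC(=O)[C@@H](OC)c4ccccc4)CC[C@]2(C)[C@@H](CCC3(C)OCCO3)C(=C)CC[C@@H]12
F5 | step 11 | 19-(tert-butyldiphenylsilyloxy)-13,13-(ethylenedioxy)-14,15,17-trinorlabdan-8-one | CC(C)(C)[Si](c1ccccc1)(c1ccccc1)OC[C@@]1(C)CCC[C@]2(C)[C@@H](CCC3(C)OCCO3)C(=O)CC[C@@H]12
F6 | step 11 | 19-(tert-butyldiphenylsilyloxy)-13,13-(ethylenedioxy)-14,15,17-trinorlabd-7-en-8-yl trifluoromethanesulfonate | CC(C)(C)[Si](c1ccccc1)(c1ccccc1)OC[C@@]1(C)CCC[C@]2(C)[C@@H](CCC3(C)OCCO3)C(OS(=O)(=O)C(F)(F)F)=CC[C@@H]12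
F7 | step 17 | tert-butyl (13Z)-19-{2-[bis(2,2,2-trifluoroethoxy)phosphoryl]propanoyloxy}labda-7,13-dien-15-oate | CC(P(=O)(OCC(F)(F)F)OCC(F)(F)F)C(=O)OC[C@@]1(C)CCC[C@]2(C)[C@@H](CC/C(C)=C\C(=O)OC(C)(C)C)C(C)=CC[C@@H]12
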